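**Plan**

- Cuts, in retrosynthetic order: (i) the C(sp3)–C(sp2) bond between the ring-bound CH2CH2 arm and the methyl-bearing alkene carbon of the 12-membered ring; (ii) the tertiary ether C–O bond; (iii) the two cyclohexene bonds CH(O)–CH2 and C(CH3)(quaternary)–CH(CH3), as a [4+2] of a 2-pyrone with a 2-alkoxypropene.
- Enabling feature: in the cyclohexene, the ether oxygen on the CH–O carbon and the CH2 arm on the quaternary C(CH3) are 1,4 and cis, with the butenolide C=C between them. This is a 2-pyrone/enol ether cycloadduct whose O–C(=O) bridge has been opened, the bridge carbonyl becoming the first arm carbon.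
- Forward, ring part: acetonedicarboxylate gives the butenolide-fused 3-methyl-2-pyrone 8; cycloaddition with the chiral isopropenyl ether 10 builds the carbocycle as bridged lactone 11; auxiliary removal, dehydration, lactone opening, directed hydrogenation and acid reduction give alcohol 17.
- Forward, bridge: epoxide 28 (Z-vinyl iodide, carbinol, 2,2-disubstituted epoxide) is made from but-2-yn-1-ol, joined to 17 through the ether, and the macrocycle is closed last by hydroboration/B-alkyl Suzuki coupling, then desilylation.
- Stereochemistry: both bridgeheads from the cycloaddition (cis through the lactone bridge; absolute sense from the 1-phenylethyl auxiliary, diastereomers separated); ring CH(CH3) by hydroxyl-directed hydrogenation; carbinol by Brown methallylation; tertiary ether carbon by syn iodocarbonate cyclisation, then inversion in the epoxide opening; Z-alkene by trans-hydroalumination/iodination, retained in the coupling.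

Key step: step 6

Assumption: the (R)-1-phenylethyl group is taken to be the auxiliary enantiomer whose major, separable adduct has the bridgehead configuration of 11; if the bias runs the other way, the commercial (S)-acetate is used and nothing else changes.

**Route**

Step 1
Reactants: 1 dimethyl 3-oxopentanedioate
Product: 2 dimethyl 2-methyl-3-oxopentanedioate
Conditions: NaH (1.0 equiv), THF, 0 °C; MeI (1.0 equiv), 0 °C to rt; fractional distillation
Reagents that add atoms: iodomethane, CI
Why: C-alkylation of a β-keto ester enolate (acetoacetic ester alkylation) with one equivalent of base and electrophile should give mainly the mono-methyl compound, and the new enolisable centre becomes sp2 in step 2.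

Step 2
Reactants: 2 dimethyl 2-methyl-3-oxopentanedioate; 3 triethyl orthoformate
Product: 5 methyl 4-hydroxy-5-methyl-6-oxo-6H-pyran-3-carboxylate, via ethoxymethylidene diester 4 (not isolated)
Conditions: Ac2O (2.5 equiv), 130 °C, volatiles distilled off; then 1 M HCl, rt
Reagents that add atoms: water, O
Why: orthoester (Claisen-type) condensation at the only free active methylene, then acid-promoted lactonisation of the derived hydroxymethylidene enol onto the methyl-branched ester arm (6-exo-trig acyl substitution), should give the 4-hydroxy-2-pyrone as it does for the unmethylated diester.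

Step 3
Reactants: 5 methyl 4-hydroxy-5-methyl-6-oxo-6H-pyran-3-carboxylate
Product: 6 methyl 5-methyl-6-oxo-4-(trifluoromethylsulfonyloxy)-6H-pyran-3-carboxylate
Conditions: Tf2O (1.1 equiv), Et3N, CH2Cl2, −78 °C
Reagents that add atoms: trifluoromethanesulfonic anhydride, O=S(=O)(OS(=O)(=O)C(F)(F)F)C(F)(F)F
Why: O-triflation of the acidic vinylogous-acid enol, routine for 4-hydroxy-2-pyrones, turns C4 into a cross-coupling electrophile.

Step 4
Reactants: 6 methyl 5-methyl-6-oxo-4-(trifluoromethylsulfonyloxy)-6H-pyran-3-carboxylate
Product: 8 7-methyl-1H-furo[3,4-c]pyran-3,6-dione (butenolide-fused 3-methyl-2-pyrone), via hydroxymethyl pyrone ester 7 (not isolated)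
Conditions: Bu3SnCH2OH (1.3 equiv), Pd(PPh3)4 (5 mol %), LiCl (3 equiv), 1,4-dioxane, 100 °C
Reagents that add atoms: (tributylstannyl)methanol, CCCC[Sn](CO)(CCCC)CCCC
Why: Stille hydroxymethylation of the electron-poor enol triflate places CH2OH next to the ester, and the cis-held alcohol and ester should lactonise in the same pot (5-exo-trig) to the butenolide.

Step 5
Reactants: 9 (R)-1-phenylethyl acetate
Product: 10 2-[(1R)-1-phenylethoxy]prop-1-ene
Conditions: Cp2TiMe2 (2 equiv), toluene, 65 °C, dark; filtration through basic alumina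
Reagents that add atoms: dimethyltitanocene, C[Ti](C)(C1C=CC=C1)C1C=CC=C1
Why: Petasis methylenation of the ester carbonyl (titanocene methylidene [2+2]/cycloreversion) converts an acetate into the isopropenyl ether without touching the benzylic stereocentre.

Step 6
Reactants: 8 7-methyl-1H-furo[3,4-c]pyran-3,6-dione; 10 2-[(1R)-1-phenylethoxy]prop-1-ene
Product: 11 (1R,4R,5R)-4,5-dimethyl-5-[(1R)-1-phenylethoxy]-2-oxabicyclo[2.2.2]oct-7-en-3-one carrying the fused –C(=O)–O–CH2– butenolide ring at C7 (C=O) and C8 (CH2), alkoxy group anti to the lactone bridge (endo adduct)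
Conditions: 10 (3 equiv), CH2Cl2, 12 kbar, 25 °C, dark; chromatography at or below 20 °C
Reagents that add atoms: none
Why: Inverse-electron-demand Diels–Alder reaction in which the nucleophilic CH2 terminus of 10 bonds first to the O–CH= carbon of 8 (β to the butenolide carbonyl, largest LUMO coefficient) and the developing oxocarbenium carbon then bonds to the methyl-bearing pyrone carbon next to the ring carbonyl, so the regiochemistry follows from the polarisation of both partners. The closest known reaction type is the [4+2] addition of electron-poor (coumalate-type) 2-pyrones to enol ethers and ketene acetals, which gives isolable 2-oxabicyclo[2.2.2]octenone lactones below the temperature of CO2 loss; high pressure is chosen because it accelerates congested cycloadditions without heat or acid. The six-membered carbocycle closes in a concerted, asynchronous suprafacial [4+2] mode (in the stepwise limit a 6-exo-trig attack of the dienolate carbon on the oxocarbenium ion), and the former pyrone C4=C5 bond is left as the butenolide alkene. The two bridgehead centres (CH–O and C–CH3) are cis by construction because the lactone bridge joins them, and their absolute configuration is relayed from the (R)-1-phenylethyl group, which shields one enol ether face while the alkoxy group sits endo under the diene; the alkoxy-bearing carbon is a transient stereocentre removed in step 8. The step needs regio-, endo- and facial selectivity and survival of the bridge: the first comes from the push–pull polarisation, the last from working at 25 °C, and because the auxiliary makes the two bridgehead antipodes diastereomeric, any minor isomer is removed by chromatography so that 11 is carried on as one stereoisomer.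

Step 7
Reactants: 11 bridged lactone adduct
Product: 12 (1R,4R,5R)-5-hydroxy-4,5-dimethyl-2-oxabicyclo[2.2.2]oct-7-en-3-one with the same fused butenolide
Conditions: H2 (1 atm), Pd(OH)2/C, EtOAc, rt
Reagents that add atoms: none
Why: hydrogenolysis of the benzylic C–O bond releases the tertiary alcohol with its configuration untouched, while the tetrasubstituted electron-poor butenolide alkene and the bridgehead allylic C–O bond (whose cleavage would require a bridgehead π-system) should not react.

Step 8
Reactants: 12 bridged tertiary alcohol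
Product: 13 (1R,4S)-4-methyl-5-methylidene-2-oxabicyclo[2.2.2]oct-7-en-3-one with the same fused butenolide
Conditions: SOCl2, pyridine, CH2Cl2, −40 to 0 °C
Reagents that add atoms: none
Why: dehydration of a tertiary alcohol through its chlorosulfite (E2): in the rigid bicyclo[2.2.2] frame no ring hydrogen is anti-periplanar to the leaving group, so pyridine should take a methyl hydrogen and give the exocyclic alkene, with the lactone bridge still protecting both ring oxygen functions and the low temperature preventing CO2 loss.

Step 9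
Reactants: 13 bridged methylidene lactone
Product: 14 (4S,7R)-7-hydroxy-4-methyl-5-methylidene-1-oxo-1,3,4,5,6,7-hexahydro-2-benzofuran-4-carboxylic acid
Conditions: LiOH·H2O (1.2 equiv), THF/H2O, 0 °C; then 1 M HCl to pH 3
Reagents that add atoms: lithium hydroxide, [Li+].[OH-]
Why: saponification (BAc2) in which hydroxide should attack the strained, non-conjugated bridging lactone in preference to the conjugated butenolide (which would reclose on acidification anyway), freeing the cis-related secondary alcohol and carboxylic acid without touching a stereocentre.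

Step 10
Reactants: 14 hydroxy acid with exocyclic methylidene
Product: 15 (4S,5R,7R)-7-hydroxy-4,5-dimethyl-1-oxo-1,3,4,5,6,7-hexahydro-2-benzofuran-4-carboxylic acid
Conditions: [Ir(cod)(PCy3)(py)]PF6 (5 mol %), H2 (1 atm), CH2Cl2, rt
Reagents that add atoms: none
Why: hydroxyl-directed hydrogenation with Crabtree's catalyst: the homoallylic alcohol and the carboxylic acid lie on the same ring face and bind iridium, so H2 should add to the exocyclic alkene from that face and place the new methyl cis to the quaternary methyl (5R), the tetrasubstituted conjugated butenolide alkene being far less reactive.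

Step 11
Reactants: 15 hydroxy acid
Product: 16 (4S,5R,7R)-7-hydroxy-4-(hydroxymethyl)-4,5-dimethyl-4,5,6,7-tetrahydro-2-benzofuran-1(3H)-one
Conditions: BH3·THF (3 equiv), THF, 0 °C to rt; aqueous work-up
Reagents that add atoms: none
Why: chemoselective borane reduction: carboxylic acids are reduced through acyloxyboranes much faster than esters or lactones, so the neopentyl acid should go to the primary alcohol with the butenolide intact.

Step 12
Reactants: 16 diol
Product: 17 [(4S,5R,7R)-7-hydroxy-4,5-dimethyl-1-oxo-1,3,4,5,6,7-hexahydro-2-benzofuran-4-yl]methyl acetate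
Conditions: AcCl (1.05 equiv), 2,4,6-collidine, CH2Cl2, −78 °C
Reagents that add atoms: acetyl chloride, CC(Cl)=O
Why: kinetically selective acylation of a primary over a secondary alcohol masks the hydroxymethyl group so that only the ring alcohol is free for the etherification.

Step 13
Reactants: 18 but-2-yn-1-ol
Product: 20 (Z)-3-iodobut-2-en-1-ol, via cyclic vinylalanate 19 (not isolated)
Conditions: Red-Al (1.5 equiv), THF, 0 °C to rt; then I2, −78 to 0 °C
Reagents that add atoms: iodine, II
Why: alkoxide-directed trans-hydroalumination of the propargylic alcohol puts aluminium on the distal alkyne carbon in a five-membered alanate, and iodinolysis with retention gives the vinyl iodide with iodine cis to CH2OH (Z).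

Step 14
Reactants: 20 (Z)-3-iodobut-2-en-1-ol
Product: 21 (Z)-3-iodobut-2-enal
Conditions: activated MnO2 (15 equiv), CH2Cl2, rt, dark
Reagents that add atoms: none
Why: allylic alcohol oxidation with MnO2 is neutral and should preserve the Z geometry of the β-iodo enal, which is used at once.

Step 15
Reactants: 21 (Z)-3-iodobut-2-enal
Product: 23 (2Z,4S)-2-iodo-6-methylhepta-2,6-dien-4-ol, via diisopinocampheylborinate 22 (not isolated)
Conditions: (−)-Ipc2BOMe (1.3 equiv), 2-methylallylmagnesium chloride (1.25 equiv), Et2O, −78 °C to rt; then 21, −78 °C; then 3 M NaOH, 30% H2O2, 0 °C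
Reagents that add atoms: 2-methylallylmagnesium chloride, CC(=C)C[Mg]Cl
Why: Brown asymmetric allylboration (methallyl variant) through a chair Zimmerman–Traxler transition state, in which the (−)-Ipc2B reagent derived from (+)-α-pinene delivers the allyl group to the Si face of the aldehyde and so sets the carbinol centre as 4S by reagent control.

Step 16
Reactants: 23 (2Z,4S)-2-iodo-6-methylhepta-2,6-dien-4-ol
Product: 24 tert-butyl (2Z,4S)-2-iodo-6-methylhepta-2,6-dien-4-yl carbonate
Conditions: Boc2O (1.5 equiv), DMAP (0.2 equiv), MeCN, rt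
Reagents that add atoms: di-tert-butyl dicarbonate, CC(C)(C)OC(=O)OC(=O)OC(C)(C)C
Why: DMAP-catalysed acylation gives the homoallylic tert-butyl carbonate needed as the internal oxygen nucleophile of the next step.

Step 17
Reactants: 24 homoallylic tert-butyl carbonate
Product: 25 (4R,6S)-4-(iodomethyl)-6-[(1Z)-2-iodoprop-1-en-1-yl]-4-methyl-1,3-dioxan-2-one
Conditions: IBr (1.5 equiv), toluene, −85 °C; Na2S2O3 quench
Reagents that add atoms: iodine monobromide, IBr
Why: Bartlett–Smith iodocarbonate cyclisation: IBr activates the electron-rich 1,1-disubstituted alkene rather than the iodoalkene, the carbonate carbonyl oxygen closes the ring in 6-exo mode through a chair with the alkenyl and CH2I groups equatorial, and loss of the tert-butyl cation should give the syn carbonate, fixing the tertiary C–O centre (4R) from the carbinol centre (the epimer, if formed, is removed after step 18).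

Step 18
Reactants: 25 cyclic iodocarbonate
Product: 27 (2S,3Z)-4-iodo-1-[(2R)-2-methyloxiran-2-yl]pent-3-en-2-ol, via iodo diol 26 (not isolated)
Conditions: K2CO3 (3 equiv), MeOH, rt
Reagents that add atoms: none
Why: carbonate methanolysis followed by intramolecular Williamson displacement of iodide by the tertiary alkoxide (3-exo-tet) gives the 2,2-disubstituted epoxide with retention at the tertiary carbon.

Step 19
Reactants: 27 epoxy alcohol
Product: 28 tert-butyl{[(2S,3Z)-4-iodo-1-[(2R)-2-methyloxiran-2-yl]pent-3-en-2-yl]oxy}dimethylsilane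
Conditions: TBSCl, imidazole, DMF, rt
Reagents that add atoms: tert-butyldimethylsilyl chloride, CC(C)(C)[Si](C)(C)Cl
Why: silylation of the secondary allylic alcohol stops it from competing as a nucleophile in the acid-catalysed etherification.

Step 20
Reactants: 17 ring alcohol acetate; 28 silyl-protected epoxide
Product: 29 [(4S,5R,7R)-7-{[(2S,4S,5Z)-4-(tert-butyldimethylsilyloxy)-1-hydroxy-6-iodo-2-methylhept-5-en-2-yl]oxy}-4,5-dimethyl-1-oxo-1,3,4,5,6,7-hexahydro-2-benzofuran-4-yl]methyl acetate
Conditions: BF3·OEt2 (0.2 equiv), CH2Cl2, −40 to −20 °C; 17 (2 equiv, surplus recovered), slow addition of 28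
Reagents that add atoms: none
Why: Lewis acid-catalysed alcoholysis of a 2,2-disubstituted epoxide, in which the ring alcohol attacks the tertiary carbon of the activated epoxide (borderline SN2, Markovnikov regiochemistry) with inversion, making the tertiary ether carbon S and releasing the epoxide oxygen as the CH2OH group.

Step 21
Reactants: 29 tertiary ether with free primary alcohol
Product: 30 the 1,4-bis(tert-butyldimethylsilyl) ether of 29 (primary CH2OH silylated)
Conditions: TBSOTf (1.3 equiv), 2,6-lutidine, CH2Cl2, −78 °C
Reagents that add atoms: tert-butyldimethylsilyl triflate, CC(C)(C)[Si](C)(C)OS(=O)(=O)C(F)(F)F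
Why: silyl triflate/lutidine silylation protects the hindered neopentyl-type primary alcohol so that the other hydroxymethyl group can be oxidised alone.

Step 22
Reactants: 30 bis-silyl ether acetate
Product: 31 (4S,5R,7R)-7-{[(2S,4S,5Z)-1,4-bis(tert-butyldimethylsilyloxy)-6-iodo-2-methylhept-5-en-2-yl]oxy}-4-(hydroxymethyl)-4,5-dimethyl-4,5,6,7-tetrahydro-2-benzofuran-1(3H)-one
Conditions: K2CO3 (0.3 equiv), MeOH, 0 °C to rt
Reagents that add atoms: none
Why: base-catalysed transesterification removes the acetate while silyl ethers, vinyl iodide and the butenolide (any methanolysis of which is reversible) should survive.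

Step 23
Reactants: 31 primary alcohol
Product: 32 the corresponding 4-carbaldehyde (4S,5R,7R)
Conditions: Dess–Martin periodinane (1.5 equiv), NaHCO3, CH2Cl2, 0 °C to rt
Reagents that add atoms: none
Why: Dess–Martin oxidation gives the non-enolisable neopentyl aldehyde under buffered, neutral conditions.

Step 24
Reactants: 32 aldehyde
Product: 33 the corresponding 4-ethenyl compound (4S,5R,7R)
Conditions: Ph3PCH3Br (2 equiv), KHMDS (1.8 equiv), THF, −78 to 0 °C
Reagents that add atoms: methyltriphenylphosphonium bromide, C[P+](c1ccccc1)(c1ccccc1)c1ccccc1.[Br-]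
Why: Wittig methylenation of the aldehyde is fast at low temperature, which should leave the lactone carbonyl and the acidic butenolide CH2 untouched.

Step 25
Reactants: 33 vinyl compound carrying the Z-vinyl iodide
Product: 35 bis(tert-butyldimethylsilyl) ether of the target, via B-alkyl-9-BBN 34 (not isolated)
Conditions: 9-BBN (2 equiv), THF, rt; then slow addition to Pd(dppf)Cl2 (20 mol %), AsPh3 (40 mol %), Cs2CO3 (3 equiv), DMF/THF/H2O, 40 °C, 1 mM
Reagents that add atoms: none
Why: anti-Markovnikov hydroboration of the only monosubstituted alkene, then intramolecular B-alkyl Suzuki–Miyaura coupling with the vinyl iodide, closes the 12-membered ring at the C(sp3)–C(sp2) bond with retention of the Z geometry.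

Step 26
Reactants: 35 bis-silyl ether of the macrocycle
Product: 36 target
Conditions: HF·pyridine, pyridine/THF, 0 °C to rt
Reagents that add atoms: none
Why: fluoride-mediated desilylation under buffered, weakly acidic conditions should free both hydroxyl groups without opening or isomerising the butenolide or ionising the tertiary ether.

**Compound list**

1 | dimethyl 3-oxopentanedioate | COC(=O)CC(=O)CC(=O)OC | starting material
2 | dimethyl 2-methyl-3-oxopentanedioate (racemic, enolisable) | COC(=O)C(C)C(=O)CC(=O)OC | intermediate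
3 | triethyl orthoformate | CCOC(OCC)OCC | starting material
4 | dimethyl 2-(ethoxymethylidene)-4-methyl-3-oxopentanedioate | CCOC=C(C(=O)OC)C(=O)C(C)C(=O)OC | intermediate
5 | methyl 4-hydroxy-5-methyl-6-oxo-6H-pyran-3-carboxylate | COC(=O)C1=COC(=O)C(C)=C1O | intermediate
6 | methyl 5-methyl-6-oxo-4-(trifluoromethylsulfonyloxy)-6H-pyran-3-carboxylate | COC(=O)C1=COC(=O)C(C)=C1OS(=O)(=O)C(F)(F)F | intermediate
7 | methyl 4-(hydroxymethyl)-5-methyl-6-oxo-6H-pyran-3-carboxylate | COC(=O)C1=COC(=O)C(C)=C1CO | intermediate
8 | 7-methyl-1H-furo[3,4-c]pyran-3,6-dione (butenolide-fused 3-methyl-2-pyrone) | CC1=C2COC(=O)C2=COC1=O | intermediate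
9 | (R)-1-phenylethyl acetate | C[C@@H](OC(C)=O)c1ccccc1 | starting material
10 | 2-[(1R)-1-phenylethoxy]prop-1-ene | C=C(C)O[C@H](C)c1ccccc1 | intermediate
11 | (1R,4R,5R)-4,5-dimethyl-5-[(1R)-1-phenylethoxy]-2-oxabicyclo[2.2.2]oct-7-en-3-one with butenolide fused at C7 (C=O)/C8 (CH2), endo-alkoxy | O1[C@@H]2C[C@@](C)(O[C@H](C)c3ccccc3)[C@](C)(C1=O)C1=C2C(=O)OC1 | intermediate
12 | (1R,4R,5R)-5-hydroxy-4,5-dimethyl analogue of 11 | O1[C@@H]2C[C@@](C)(O)[C@](C)(C1=O)C1=C2C(=O)OC1 | intermediate
13 | (1R,4S)-4-methyl-5-methylidene-2-oxabicyclo[2.2.2]oct-7-en-3-one with the same fused butenolide | O1[C@@H]2CC(=C)[C@](C)(C1=O)C1=C2C(=O)OC1 | intermediate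
14 | (4S,7R)-7-hydroxy-4-methyl-5-methylidene-1-oxo-1,3,4,5,6,7-hexahydro-2-benzofuran-4-carboxylic acid | O[C@@H]1CC(=C)[C@](C)(C(O)=O)C2=C1C(=O)OC2 | intermediate
15 | (4S,5R,7R)-7-hydroxy-4,5-dimethyl-1-oxo-1,3,4,5,6,7-hexahydro-2-benzofuran-4-carboxylic acid | O[C@@H]1C[C@@H](C)[C@](C)(C(O)=O)C2=C1C(=O)OC2 | intermediate
16 | (4S,5R,7R)-7-hydroxy-4-(hydroxymethyl)-4,5-dimethyl-4,5,6,7-tetrahydro-2-benzofuran-1(3H)-one | O[C@@H]1C[C@@H](C)[C@](C)(CO)C2=C1C(=O)OC2 | intermediate
17 | [(4S,5R,7R)-7-hydroxy-4,5-dimethyl-1-oxo-1,3,4,5,6,7-hexahydro-2-benzofuran-4-yl]methyl acetate | O[C@@H]1C[C@@H](C)[C@](C)(COC(C)=O)C2=C1C(=O)OC2 | intermediate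
18 | but-2-yn-1-ol | CC#CCO | starting material
19 | sodium cyclic (Z)-vinylalanate of but-2-yn-1-ol (Al on C3, bound to the alkoxide) | C/C1=C/CO[Al-]1(OCCOC)OCCOC.[Na+] | intermediate
20 | (Z)-3-iodobut-2-en-1-ol | C/C(I)=C/CO | intermediate
21 | (Z)-3-iodobut-2-enal | C/C(I)=C/C=O | intermediate
22 | diisopinocampheylborinate of 23 | C/C(I)=C/[C@@H](OB([C@@H]1C[C@@H]2C[C@H]([C@H]1C)C2(C)C)[C@@H]1C[C@@H]2C[C@H]([C@H]1C)C2(C)C)CC(C)=C | intermediate
23 | (2Z,4S)-2-iodo-6-methylhepta-2,6-dien-4-ol | C/C(I)=C/[C@@H](O)CC(C)=C | intermediate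
24 | tert-butyl (2Z,4S)-2-iodo-6-methylhepta-2,6-dien-4-yl carbonate | C/C(I)=C/[C@@H](OC(=O)OC(C)(C)C)CC(C)=C | intermediate
25 | (4R,6S)-4-(iodomethyl)-6-[(1Z)-2-iodoprop-1-en-1-yl]-4-methyl-1,3-dioxan-2-one | C/C(I)=C/[C@@H]1C[C@](C)(CI)OC(=O)O1 | intermediate
26 | (2R,4S,5Z)-1,6-diiodo-2-methylhept-5-ene-2,4-diol | C/C(I)=C/[C@@H](O)C[C@@](C)(O)CI | intermediate
27 | (2S,3Z)-4-iodo-1-[(2R)-2-methyloxiran-2-yl]pent-3-en-2-ol | C/C(I)=C/[C@@H](O)C[C@]1(C)CO1 | intermediate
28 | tert-butyl{[(2S,3Z)-4-iodo-1-[(2R)-2-methyloxiran-2-yl]pent-3-en-2-yl]oxy}dimethylsilane | C/C(I)=C/[C@@H](O[Si](C)(C)C(C)(C)C)C[C@]1(C)CO1 | intermediate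
29 | [(4S,5R,7R)-7-{[(2S,4S,5Z)-4-(tert-butyldimethylsilyloxy)-1-hydroxy-6-iodo-2-methylhept-5-en-2-yl]oxy}-4,5-dimethyl-1-oxo-1,3,4,5,6,7-hexahydro-2-benzofuran-4-yl]methyl acetate | C/C(I)=C/[C@@H](O[Si](C)(C)C(C)(C)C)C[C@@](C)(CO)O[C@@H]1C[C@@H](C)[C@](C)(COC(C)=O)C2=C1C(=O)OC2 | intermediate
30 | 1,4-bis(tert-butyldimethylsilyl) ether of 29 | C/C(I)=C/[C@@H](O[Si](C)(C)C(C)(C)C)C[C@@](C)(CO[Si](C)(C)C(C)(C)C)O[C@@H]1C[C@@H](C)[C@](C)(COC(C)=O)C2=C1C(=O)OC2 | intermediate
31 | (4S,5R,7R)-7-{[(2S,4S,5Z)-1,4-bis(tert-butyldimethylsilyloxy)-6-iodo-2-methylhept-5-en-2-yl]oxy}-4-(hydroxymethyl)-4,5-dimethyl-4,5,6,7-tetrahydro-2-benzofuran-1(3H)-one | C/C(I)=C/[C@@H](O[Si](C)(C)C(C)(C)C)C[C@@](C)(CO[Si](C)(C)C(C)(C)C)O[C@@H]1C[C@@H](C)[C@](C)(CO)C2=C1C(=O)OC2 | intermediate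
32 | 4-carbaldehyde corresponding to 31 (4S,5R,7R) | C/C(I)=C/[C@@H](O[Si](C)(C)C(C)(C)C)C[C@@](C)(CO[Si](C)(C)C(C)(C)C)O[C@@H]1C[C@@H](C)[C@](C)(C=O)C2=C1C(=O)OC2 | intermediate
33 | 4-ethenyl compound corresponding to 32 (4S,5R,7R) | C/C(I)=C/[C@@H](O[Si](C)(C)C(C)(C)C)C[C@@](C)(CO[Si](C)(C)C(C)(C)C)O[C@@H]1C[C@@H](C)[C@](C)(C=C)C2=C1C(=O)OC2 | intermediate
34 | 4-[2-(9-borabicyclo[3.3.1]nonan-9-yl)ethyl] compound from 33 | C/C(I)=C/[C@@H](O[Si](C)(C)C(C)(C)C)C[C@@](C)(CO[Si](C)(C)C(C)(C)C)O[C@@H]1C[C@@H](C)[C@](C)(CCB3C4CCCC3CCC4)C2=C1C(=O)OC2 | intermediate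
35 | bis(tert-butyldimethylsilyl) ether of the target (secondary allylic O and primary CH2O silylated) | C/C1=C/[C@@H](O[Si](C)(C)C(C)(C)C)C[C@@](C)(CO[Si](C)(C)C(C)(C)C)O[C@@H]2C[C@@H](C)[C@](C)(CC1)C1=C2C(=O)OC1 | intermediate
36 | target | C/C1=C/[C@@H](O)C[C@@](C)(CO)O[C@@H]2C[C@@H](C)[C@](C)(CC1)C1=C2C(=O)OC1 | target

**Totals**

Total step count: 26. Longest linear sequence: 18 steps (1–4, 6–12, 20–26).

**Steps most likely to fail**

Step 6 (cycloaddition). After the first C–C bond has formed, closure between two fully substituted carbons may be slower than proton loss from the oxocarbenium ion or reversion. The small auxiliary may discriminate the faces only weakly, and the adduct may extrude CO2 during handling. The fallback sets out from 8 and comes back at 13, so steps 7 and 8 fall away; it moves the dienophile to the ketone oxidation level. (2R,3R)-Butane-2,3-diol and bromoacetaldehyde diethyl acetal (TsOH, toluene, ethanol distilled off) give (4R,5R)-2-(bromomethyl)-4,5-dimethyl-1,3-dioxolane F1. KOt-Bu in THF eliminates HBr to the C2-symmetric ketene acetal (4R,5R)-4,5-dimethyl-2-methylidene-1,3-dioxolane F2, a stronger nucleophile for which no endo/exo question exists. Its [4+2] addition to 8 (toluene, 25 °C) should give the spiro-ketal bridged lactone F3 as two bridgehead diastereomers, which are separated. Aqueous acid (TsOH, acetone/H2O) releases the bridged keto lactone F4, and Lombardo methylenation (Zn, CH2Br2, TiCl4, THF, 0 °C) converts its ketone into the exocyclic alkene of 13.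

Step 20 (etherification). Lewis acid-induced hydride shift of the epoxide to an aldehyde, or oligomerisation through the newly formed primary alcohol, may consume 28 faster than the hindered secondary alcohol captures it. Partial ionisation may also erode the inversion at the tertiary carbon. The fallback sets out from 17 and 23 and comes back at 29; it forms the ether by Markovnikov alkoxymercuration instead of epoxide opening. Alcohol 23 is silylated (TBSCl, imidazole, DMF) to tert-butyl{[(2Z,4S)-2-iodo-6-methylhepta-2,6-dien-4-yl]oxy}dimethylsilane F5. Hg(O2CCF3)2 (CH2Cl2, −20 °C) activates its 1,1-disubstituted alkene, and 17 adds to the tertiary carbon to give the alkylmercury trifluoroacetate F6. Oxidative demercuration (NaBH4, O2, DMF, 0 °C) turns CH2Hg into CH2OH and should give 29 together with its epimer at the ether carbon. That epimer must be removed by chromatography, because this variant has no control over that centre.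

Step 25 (macrocyclisation). Intermolecular coupling, protodeboronation or β-hydride elimination may outrun closure of the strained bridged 12-membered ring under the aqueous basic conditions. The fallback sets out from 33 and comes back at 35; the alkyl partner is made as an isolable iodide and coupled as an organozinc without base. Hydroboration of 33 with 9-BBN and oxidation with NaBO3 give the 4-(2-hydroxyethyl) primary alcohol F7. I2, PPh3 and imidazole (CH2Cl2, 0 °C) convert it into the primary iodide F8. Activated zinc dust (DMA, 30 °C) inserts into the C(sp3)–I bond only, giving the alkylzinc iodide F9, which is not isolated. Slow addition of F9 to Pd2(dba)3/SPhos (THF/DMA, 40 °C, high dilution) effects an intramolecular Negishi coupling with the vinyl iodide and should give 35.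

**Further compounds**

F1 | step 6 | (4R,5R)-2-(bromomethyl)-4,5-dimethyl-1,3-dioxolane | BrCC1O[C@H](C)[C@@H](C)O1
F2 | step 6 | (4R,5R)-4,5-dimethyl-2-methylidene-1,3-dioxolane | C=C1O[C@H](C)[C@@H](C)O1
F3 | step 6 | spiro-ketal bridged lactone (ketal of F4 with (2R,3R)-butane-2,3-diol; bridgeheads as in 13) | O1[C@@H]2CC3(O[C@H](C)[C@@H](C)O3)[C@](C)(C1=O)C1=C2C(=O)OC1
F4 | step 6 | bridged keto lactone (5-oxo analogue of 13) | O1[C@@H]2CC(=O)[C@](C)(C1=O)C1=C2C(=O)OC1
F5 | step 20 | tert-butyl{[(2Z,4S)-2-iodo-6-methylhepta-2,6-dien-4-yl]oxy}dimethylsilane | C/C(I)=C/[C@@H](O[Si](C)(C)C(C)(C)C)CC(C)=C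
F6 | step 20 | alkylmercury trifluoroacetate (29 with CH2HgO2CCF3 in place of CH2OH) | C/C(I)=C/[C@@H](O[Si](C)(C)C(C)(C)C)C[C@@](C)(C[Hg]OC(=O)C(F)(F)F)O[C@@H]1C[C@@H](C)[C@](C)(COC(C)=O)C2=C1C(=O)OC2
F7 | step 25 | 4-(2-hydroxyethyl) primary alcohol from 33 | C/C(I)=C/[C@@H](O[Si](C)(C)C(C)(C)C)C[C@@](C)(CO[Si](C)(C)C(C)(C)C)O[C@@H]1C[C@@H](C)[C@](C)(CCO)C2=C1C(=O)OC2
F8 | step 25 | 4-(2-iodoethyl) primary iodide | C/C(I)=C/[C@@H](O[Si](C)(C)C(C)(C)C)C[C@@](C)(CO[Si](C)(C)C(C)(C)C)O[C@@H]1C[C@@H](C)[C@](C)(CCI)C2=C1C(=O)OC2
F9 | step 25 | alkylzinc iodide from F8 | C/C(I)=C/[C@@H](O[Si](C)(C)C(C)(C)C)C[C@@](C)(CO[Si](C)(C)C(C)(C)C)O[C@@H]1C[C@@H](C)[C@](C)(CC[Zn]I)C2=C1C(=O)OC2
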